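**Retrosynthetic overview**
1. Target ⇒ α-methylene 8α,12-lactone: the lactone masks O-8 and C12 while the only free secondary hydroxyl (O-6) is angeloylated; C1 ketone reduction and lactone saponification/O-methylation finish.
2. Lactone and ring B (formed second) ⇒ ring-A keto aldehyde carrying an (E)-alkenyl malonate on C10: a Prins cyclisation makes C6–C7 and a malonate carbonyl captures C8 (C8–O) in the same step.
3. Keto aldehyde ⇒ epoxy alcohol + dienyl malonate: Cp2TiCl-mediated radical epoxide opening/1,6-addition creates the C10 quaternary centre; Mukaiyama hydration gives the C4 carbinol.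
4. Epoxy alcohol ⇒ achiral dienyl carbinol: catalytic enantioselective, hydroxyl-directed mono-epoxidation chooses one of two mirror-related olefins (key step).
5. Dienyl carbinol ⇒ 2,6-dimethylbenzoic acid: Birch reduction turns the arene into ring A (formed first), then hydride reduction.

Numbering: eudesmane numbering throughout (ring A = C1–C5, C10; ring B = C5–C10; C14 on C10, C15 on C4, C11–C13 on C7; α = face opposite the C10 methyl).
The ligand antipode in step 3 is the one that gives the enantiomer drawn for 4.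

**Step 1**
Reactants: 1 2,6-dimethylbenzoic acid
Product: 2 2,6-dimethylcyclohexa-2,5-diene-1-carboxylic acid (achiral; mirror plane through C1 and C4)
Conditions: Li, NH3(l), THF, −78 °C; then NH4Cl
Reagents that add atoms: none
Why: Birch reduction of a benzoate, in which the carboxylate directs protonation to the ipso and para carbons, so the arene becomes the non-conjugated 1,4-dihydro acid with both methyl groups left on the double bonds.

**Step 2**
Reactants: 2 2,6-dimethylcyclohexa-2,5-diene-1-carboxylic acid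
Product: 3 (2,6-dimethylcyclohexa-2,5-dien-1-yl)methanol (achiral)
Conditions: LiAlH4, Et2O, 0 °C → rt
Reagents that add atoms: none
Why: LiAlH4 reduction of the carboxylic acid to the primary alcohol; the isolated trisubstituted olefins are inert to hydride.

**Step 3**
Reactants: 3 (2,6-dimethylcyclohexa-2,5-dien-1-yl)methanol
Product: 4 [(1S,2R,6R)-1,3-dimethyl-7-oxabicyclo[4.1.0]hept-3-en-2-yl]methanol (mono-epoxide on C10–C1, cis to CH2OH)
Conditions: VO(OiPr)3 (2 mol%), trans-N,N'-(cyclohexane-1,2-diyl)bis(N-hydroxy-2,2-diphenylacetamide) (4 mol%; the enantiomer that gives 4), cumene hydroperoxide (1.05 equiv), toluene, 0 °C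
Reagents that add atoms: cumene hydroperoxide, CC(C)(OO)c1ccccc1
Why: Proposed new method: the vanadium alkoxide of the homoallylic alcohol delivers peroxide oxygen to the olefin face cis to CH2OH and the chiral bishydroxamate ligand should select one of the two enantiotopic olefins, fixing C5, C10 and C1 at once (any mismatched mono-epoxide is drained to bis-epoxide); the closest known reaction is the vanadium/bishydroxamic acid asymmetric epoxidation of homoallylic alcohols.

**Step 4**
Reactants: 5 acrolein; 6 dibenzyl malonate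
Product: 7 dibenzyl 2-(prop-2-en-1-ylidene)malonate
Conditions: TiCl4, pyridine, THF, 0 °C → rt
Reagents that add atoms: none
Why: Knoevenagel condensation under Lehnert conditions, which tolerate the polymerisation-prone enal and give the cross-conjugated dienyl malonate.

**Step 5**
Reactants: 4 [(1S,2R,6R)-1,3-dimethyl-7-oxabicyclo[4.1.0]hept-3-en-2-yl]methanol; 7 dibenzyl 2-(prop-2-en-1-ylidene)malonate
Product: 8 dibenzyl 2-[(1E)-3-[(1R,2R,6S)-2-hydroxy-6-(hydroxymethyl)-1,5-dimethylcyclohex-4-en-1-yl]prop-1-en-1-yl]malonate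
Conditions: Cp2TiCl2 (2.5 equiv), Zn dust, THF, rt; then 4 and 7, −20 °C → rt; 1 M HCl
Reagents that add atoms: none
Why: Proposed new method: reductive epoxide opening by Cp2TiCl (trivalent titanium; Nugent–RajanBabu reaction, known with acrylates) gives the tertiary C10 radical, which should add to the unsubstituted terminus of the doubly activated diene (1,6-Giese addition) anti to the flanking titanoxy and hydroxymethyl groups (C9 α, C14 β), and a second Cp2TiCl reduces the s-trans allyl-malonyl radical to an enolate whose kinetic C-protonation leaves the (E)-β,γ-olefin.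

**Step 6**
Reactants: 8 dibenzyl 2-[(1E)-3-[(1R,2R,6S)-2-hydroxy-6-(hydroxymethyl)-1,5-dimethylcyclohex-4-en-1-yl]prop-1-en-1-yl]malonate
Product: 9 dibenzyl 2-[(1E)-3-[(1R,2R,5R,6S)-2,5-dihydroxy-6-(hydroxymethyl)-1,5-dimethylcyclohexyl]prop-1-en-1-yl]malonate
Conditions: Co(acac)2 (20 mol%), PhSiH3, O2 (1 atm), i-PrOH–THF, 0 °C → rt
Reagents that add atoms: dioxygen, O=O
Why: Mukaiyama hydration (hydrogen-atom transfer then O2 trapping) prefers the trisubstituted ring olefin over the internal disubstituted one, gives the tertiary C4 radical, and O2 enters from the α face, anti to the axial C10 methyl and the C5 substituent, giving the 4α-alcohol.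

**Step 7**
Reactants: 9 dibenzyl 2-[(1E)-3-[(1R,2R,5R,6S)-2,5-dihydroxy-6-(hydroxymethyl)-1,5-dimethylcyclohexyl]prop-1-en-1-yl]malonate
Product: 10 dibenzyl 2-[(1E)-3-[(1R,2R,3R)-2-formyl-3-hydroxy-1,3-dimethyl-6-oxocyclohexyl]prop-1-en-1-yl]malonate
Conditions: (COCl)2 (2.4 equiv), DMSO, CH2Cl2, −78 °C; Et3N, −78 → −30 °C
Reagents that add atoms: none
Why: Swern oxidation activates both alcohols before any carbonyl exists, so the primary alcohol gives the C6 aldehyde and the secondary one the C1 ketone without lactol or lactone formation, while the tertiary alcohol and the C5 configuration survive at low temperature.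

**Step 8**
Reactants: 10 dibenzyl 2-[(1E)-3-[(1R,2R,3R)-2-formyl-3-hydroxy-1,3-dimethyl-6-oxocyclohexyl]prop-1-en-1-yl]malonate
Product: 11 benzyl 4α,6α-dihydroxy-1-oxoeudesman-12,8α-olid-13-oate (trans-decalin; 10β-methyl; 5α-H; 7α-H; 8β-H; C11 epimers)
Conditions: SnCl4 (3 equiv), CH2Cl2, −78 → −30 °C; aq. NaHCO3
Reagents that add atoms: none
Why: Proposed new method: a Lewis-acid Prins carbocyclisation (6-endo; closest precedents are SnCl4-mediated cyclisations of 5-alkenals and ester-terminated cation–olefin cyclisations) through a chair in which the chelated aldehyde oxygen is equatorial (6α-OH) and the (E)-olefin substituent is equatorial (7β), with anti addition letting a malonate carbonyl capture C8 equatorially and chloride removing its benzyl group to give the trans-fused 8α,12-lactone on a decalin that is trans because C5 and C10 were set trans earlier.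

**Step 9**
Reactants: 11 benzyl 4α,6α-dihydroxy-1-oxoeudesman-12,8α-olid-13-oate
Product: 13 4α,6α-dihydroxy-1-oxoeudesm-11(13)-en-12,8α-olide, via carboxylic acid 12 (not isolated)
Conditions: H2 (1 atm), Pd/C, EtOAc, rt; filter; 37% aq. HCHO, Et2NH, AcOH, THF, rt → 50 °C
Reagents that add atoms: formaldehyde, C=O
Why: Hydrogenolysis frees the malonic half-acid, and a Mannich condensation followed by decarboxylative elimination (the classical α-methylene lactone synthesis) installs the exocyclic methylene without strong base, so the C1 ketone is not enolised.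

**Step 10**
Reactants: 13 4α,6α-dihydroxy-1-oxoeudesm-11(13)-en-12,8α-olide; 14 angelic acid
Product: 16 6α-angeloyloxy-4α-hydroxy-1-oxoeudesm-11(13)-en-12,8α-olide, via mixed anhydride 15 (not isolated)
Conditions: 14, 2,4,6-trichlorobenzoyl chloride, Et3N, toluene, rt; then 13, toluene, 80 °C
Reagents that add atoms: none
Why: Yamaguchi-type esterification with the preformed angelic mixed anhydride acylates the only secondary hydroxyl (O-8 is in the lactone, C1 is a ketone, the C4 hydroxyl is tertiary), and DMAP-free conditions avoid Z→E isomerisation to the tiglate.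

**Step 11**
Reactants: 16 6α-angeloyloxy-4α-hydroxy-1-oxoeudesm-11(13)-en-12,8α-olide
Product: 17 6α-angeloyloxy-1β,4α-dihydroxyeudesm-11(13)-en-12,8α-olide
Conditions: NaBH4, CeCl3·7H2O, MeOH, −78 °C
Reagents that add atoms: none
Why: Luche reduction delivers hydride 1,2 to the C1 ketone from the α face (axial attack, away from the β methyl on C10) to give the equatorial 1β-alcohol while leaving the α-methylene lactone and the angelate untouched.

**Step 12**
Reactants: 17 6α-angeloyloxy-1β,4α-dihydroxyeudesm-11(13)-en-12,8α-olide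
Product: 19 methyl 6α-angeloyloxy-1β,4α,8α-trihydroxyeudesm-11(13)-en-12-oate (target; 1R,4R,5S,6S,7R,8S,10R), via lithium carboxylate 18 (not isolated)
Conditions: LiOH·H2O (1.2 equiv), THF–H2O, 0 °C; evaporate; MeI, DMF, 0 °C → rt
Reagents that add atoms: lithium hydroxide, [Li+].[OH-]; iodomethane, CI
Why: Saponification of the strained trans-fused lactone is much faster than that of the hindered angelate, and O-alkylation of the carboxylate with MeI fixes the open hydroxy ester before it can relactonise.

**Compound list**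
1 | 2,6-dimethylbenzoic acid | Cc1cccc(C)c1C(=O)O | starting material
2 | 2,6-dimethylcyclohexa-2,5-diene-1-carboxylic acid | OC(=O)C1C(C)=CCC=C1C | intermediate
3 | (2,6-dimethylcyclohexa-2,5-dien-1-yl)methanol | OCC1C(C)=CCC=C1C | intermediate
4 | [(1S,2R,6R)-1,3-dimethyl-7-oxabicyclo[4.1.0]hept-3-en-2-yl]methanol | OC[C@H]1C(C)=CC[C@H]2O[C@@]12C | intermediate
5 | acrolein | C=CC=O | starting material
6 | dibenzyl malonate | O=C(CC(=O)OCc1ccccc1)OCc1ccccc1 | starting material
7 | dibenzyl 2-(prop-2-en-1-ylidene)malonate | C=CC=C(C(=O)OCc1ccccc1)C(=O)OCc1ccccc1 | intermediate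
8 | dibenzyl 2-[(1E)-3-[(1R,2R,6S)-2-hydroxy-6-(hydroxymethyl)-1,5-dimethylcyclohex-4-en-1-yl]prop-1-en-1-yl]malonate | OC[C@@H]1[C@@](C)(C/C=C/C(C(=O)OCc2ccccc2)C(=O)OCc2ccccc2)[C@H](O)CC=C1C | intermediate
9 | dibenzyl 2-[(1E)-3-[(1R,2R,5R,6S)-2,5-dihydroxy-6-(hydroxymethyl)-1,5-dimethylcyclohexyl]prop-1-en-1-yl]malonate | OC[C@@H]1[C@@](C)(C/C=C/C(C(=O)OCc2ccccc2)C(=O)OCc2ccccc2)[C@H](O)CC[C@@]1(C)O | intermediate
10 | dibenzyl 2-[(1E)-3-[(1R,2R,3R)-2-formyl-3-hydroxy-1,3-dimethyl-6-oxocyclohexyl]prop-1-en-1-yl]malonate | O=C[C@@H]1[C@@](C)(C/C=C/C(C(=O)OCc2ccccc2)C(=O)OCc2ccccc2)C(=O)CC[C@@]1(C)O | intermediate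
11 | benzyl 4α,6α-dihydroxy-1-oxoeudesman-12,8α-olid-13-oate (C11 epimers) | O=C(OCc1ccccc1)C1C(=O)O[C@H]2C[C@@]3(C)C(=O)CC[C@@](C)(O)[C@@H]3[C@@H](O)[C@H]12 | intermediate
12 | 4α,6α-dihydroxy-1-oxoeudesman-12,8α-olid-13-oic acid (C11 epimers) | OC(=O)C1C(=O)O[C@H]2C[C@@]3(C)C(=O)CC[C@@](C)(O)[C@@H]3[C@@H](O)[C@H]12 | intermediate
13 | 4α,6α-dihydroxy-1-oxoeudesm-11(13)-en-12,8α-olide | C=C1C(=O)O[C@H]2C[C@@]3(C)C(=O)CC[C@@](C)(O)[C@@H]3[C@@H](O)[C@H]12 | intermediate
14 | angelic acid, (Z)-2-methylbut-2-enoic acid | C/C=C(/C)C(=O)O | starting material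
15 | (Z)-2-methylbut-2-enoic 2,4,6-trichlorobenzoic anhydride | C/C=C(/C)C(=O)OC(=O)c1c(Cl)cc(Cl)cc1Cl | intermediate
16 | 6α-angeloyloxy-4α-hydroxy-1-oxoeudesm-11(13)-en-12,8α-olide | C=C1C(=O)O[C@H]2C[C@@]3(C)C(=O)CC[C@@](C)(O)[C@@H]3[C@@H](OC(=O)/C(C)=C\C)[C@H]12 | intermediate
17 | 6α-angeloyloxy-1β,4α-dihydroxyeudesm-11(13)-en-12,8α-olide | C=C1C(=O)O[C@H]2C[C@@]3(C)[C@H](O)CC[C@@](C)(O)[C@@H]3[C@@H](OC(=O)/C(C)=C\C)[C@H]12 | intermediate
18 | lithium 6α-angeloyloxy-1β,4α,8α-trihydroxyeudesm-11(13)-en-12-oate | [Li+].C=C(C(=O)[O-])[C@H]1[C@H](OC(=O)/C(C)=C\C)[C@@H]2[C@@](C)(C[C@@H]1O)[C@H](O)CC[C@@]2(C)O | intermediate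
19 | methyl 6α-angeloyloxy-1β,4α,8α-trihydroxyeudesm-11(13)-en-12-oate (CNP0136844.1) | C=C(C(=O)OC)[C@H]1[C@H](OC(=O)/C(C)=C\C)[C@@H]2[C@@](C)(C[C@@H]1O)[C@H](O)CC[C@@]2(C)O | target

**Step count**
Total steps: 12. Longest linear sequence: 11 steps (1 → 19 through steps 1–3 and 5–12); step 4 is a one-step side branch.

**Three steps most likely to fail**

Step 3 (desymmetrising epoxidation). Ring-bound trisubstituted homoallylic olefins are at the edge of the catalyst's known scope, so olefin selection may be poor and bis-epoxidation may cost yield. Fallback, setting out from 3 and returning at 4: racemic syn-epoxidation with VO(acac)2/t-BuOOH gives 4 together with its mirror image, the (1R,2S,6S)-epoxy alcohol F1. Kinetic resolution with an F1-selective lipase (chosen from a commercial panel) and vinyl acetate acylates the unwanted enantiomer to its acetate F2, which is removed by chromatography, and the remaining 4 goes on to step 5.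

Step 5 (radical 1,6-addition). The vinylogous acceptor is untested in this reaction; titanium may reduce or polymerise 7, the tertiary radical may lose a β-hydrogen, or protonation may give the conjugated alkylidene malonate. Fallback, setting out from 4 and returning at 8: the classical Cp2TiCl coupling with acrylonitrile gives the hydroxy nitrile F3 with the same anti selectivity at C10. DIBAL-H reduces it to the aldehyde F4 (a δ-lactol with the C1 hydroxyl). Knoevenagel condensation with 6 gives the alkylidene malonate F5 (or its oxa-Michael tautomer). Excess LiHMDS, then kinetic protonation at −78 °C, moves the double bond out of conjugation and gives 8.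

Step 8 (Prins–lactonisation). The olefin is deactivated by the allylic malonate, and 5-exo or ene closure, or axial capture giving a cis-lactone, could compete. Fallback, setting out from 9 and returning at 11, closes ring B by a reversible aldol addition instead of a cation–olefin reaction:
- Tsuji–Wacker oxidation (PdCl2, CuCl, O2, DMF–H2O) gives the C8 ketone F6, oxygen entering distal to the malonate.
- TEMPO/PhI(OAc)2 oxidises only the primary alcohol, stopping at the hydroxy aldehyde F7 (lactol form).
- DBU-mediated intramolecular aldol addition under thermodynamic control gives the all-equatorial 6α-hydroxy-8-oxo decalin F8.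
- SmI2/H2O/Et3N reduces the C8 ketone to the equatorial 8α-alcohol, which lactonises onto the malonate to the 1β-hydroxy lactone F9.
- One equivalent of DMP oxidises the less hindered C1 alcohol and gives 11.

**Further compounds**
F1 | step 3 | [(1R,2S,6S)-1,3-dimethyl-7-oxabicyclo[4.1.0]hept-3-en-2-yl]methanol (enantiomer of 4) | OC[C@@H]1C(C)=CC[C@@H]2O[C@]12C
F2 | step 3 | [(1R,2S,6S)-1,3-dimethyl-7-oxabicyclo[4.1.0]hept-3-en-2-yl]methyl acetate | CC(=O)OC[C@@H]1C(C)=CC[C@@H]2O[C@]12C
F3 | step 5 | 3-[(1R,2R,6S)-2-hydroxy-6-(hydroxymethyl)-1,5-dimethylcyclohex-4-en-1-yl]propanenitrile | OC[C@@H]1[C@@](C)(CCC#N)[C@H](O)CC=C1C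
F4 | step 5 | 3-[(1R,2R,6S)-2-hydroxy-6-(hydroxymethyl)-1,5-dimethylcyclohex-4-en-1-yl]propanal | OC[C@@H]1[C@@](C)(CCC=O)[C@H](O)CC=C1C
F5 | step 5 | dibenzyl 2-[3-[(1R,2R,6S)-2-hydroxy-6-(hydroxymethyl)-1,5-dimethylcyclohex-4-en-1-yl]propylidene]malonate | OC[C@@H]1[C@@](C)(CCC=C(C(=O)OCc2ccccc2)C(=O)OCc2ccccc2)[C@H](O)CC=C1C
F6 | step 8 | dibenzyl 2-[3-[(1R,2R,5R,6S)-2,5-dihydroxy-6-(hydroxymethyl)-1,5-dimethylcyclohexyl]-2-oxopropyl]malonate | OC[C@@H]1[C@@](C)(CC(=O)CC(C(=O)OCc2ccccc2)C(=O)OCc2ccccc2)[C@H](O)CC[C@@]1(C)O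
F7 | step 8 | dibenzyl 2-[3-[(1R,2R,3R,6R)-2-formyl-3,6-dihydroxy-1,3-dimethylcyclohexyl]-2-oxopropyl]malonate | O=C[C@@H]1[C@@](C)(CC(=O)CC(C(=O)OCc2ccccc2)C(=O)OCc2ccccc2)[C@H](O)CC[C@@]1(C)O
F8 | step 8 | dibenzyl 1β,4α,6α-trihydroxy-8-oxoeudesmane-12,13-dioate (7α-H) | O=C(OCc1ccccc1)C(C(=O)OCc1ccccc1)[C@H]1[C@H](O)[C@@H]2[C@@](C)(CC1=O)[C@H](O)CC[C@@]2(C)O
F9 | step 8 | benzyl 1β,4α,6α-trihydroxyeudesman-12,8α-olid-13-oate (C11 epimers) | O=C(OCc1ccccc1)C1C(=O)O[C@H]2C[C@@]3(C)[C@H](O)CC[C@@](C)(O)[C@@H]3[C@@H](O)[C@H]12
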